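**Remark (assumption):** the target has no stereocentre or other stereogenic element, so "single enantiomer" is read as the single achiral constitution of the SMILES; no step has to set configuration.

## Structural features

The target is an achiral meta-depside: two densely substituted benzene rings joined by one aryl ester, with no ring fusion and no stereocentre. Ring A is a 3-formyl-2-hydroxy-4-methoxy-6-methylbenzoyl unit whose carbonyl carbon sits between O-2 and the C6 methyl. Ring B is 3-formyl-2,4-dihydroxy-6-methylbenzoic acid carrying the ester oxygen on C5, between the C4 hydroxyl and the C6 methyl. Both rings are thus the same haematommic acid skeleton, once methylated at O-4 (ring A) and once oxygenated at C5 (ring B). The fragile groups are two salicylaldehyde-type formyl groups (Dakin or Baeyer–Villiger oxidation, reduction), the depside ester (hydrolysis, acyl shift under base) and a β-resorcylic acid that decarboxylates on heating. The real difficulty is the C5(ring B)–O–C(=O)(ring A) link: an ester between a di-ortho-substituted benzoyl carbon and a di-ortho-substituted phenolic oxygen that must also be told apart from O-2 and O-4. The key step exploits the fact that in the B ring lacking the C5 oxygen, C5 is the only hydrogen-bearing ring carbon and lies ortho to O-4 and para to O-2; the aryl C5–O bond of the depside is made there by C–H aroyloxylation, not the acyl–oxygen bond.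

## Logic of the disconnections

**14 to 13.** The benzyl–oxygen bond of the ring B carboxylate is cut. The free acid is prone to decarboxylation and the depside ester to base, so the last step must be neutral and cold; hydrogenolysis meets this. The forward step must leave two aryl aldehydes untouched.

**13 to 12.** The O–CH2 bond of a methoxymethyl ether on O-2 of ring A is cut. The ether is there only because the key step needs ring A without a free phenol. Its removal must not touch the depside ester, which points to acid.

**12 to 4 and 10 (key).** The bond between C5 of ring B and the ester oxygen is cut, not the acyl–oxygen bond. The ring B partner then becomes 4, which has its single aromatic C–H exactly at C5, so no 2,4,5-trioxygenated ring has to be built and no choice among three hydroxyls has to be made. The ring A partner becomes an electrophilic aroyloxy donor, peroxide 10. In one sentence: 12 arises by aroyloxylation of the only ring C–H of 4 with 10. The forward step demands attack of C5 on the O–O bond in preference to attack on the hindered carbonyl or ipso attack at C1 or C3, and survival of two formyl groups.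

**10 to 7.** The O–O bond is cut, giving two molecules of 7 and hydrogen peroxide. The symmetrical peroxide needs no second acid; the half that is not transferred in the key step returns as 7. The forward step must double-acylate hydrogen peroxide with a hindered acid without oxidising the formyl group.

**7 to 6 to 5 to 4.** The benzyl ester C–O bond, the MOM O–C bond and the O-4 methyl bond are cut in turn. This leads ring A back to the same compound 4 that serves as the ring B partner, so one monomer feeds both halves. The forward steps need selective methylation of O-4 over the doubly chelated O-2, and a hydrogenolysis that spares the MOM ether and the aldehyde.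

**4 to 2 to 1.** The C3–CHO bond and the benzyl ester bond are cut, arriving at commercial orsellinic acid 1. The forward formylation must go to C3 (between the two hydroxyls) and not to C5.

## Other disconnections considered

**Alternative 1:** the acyl–oxygen bond of the depside is cut (the first idea). Forward, acid A1 is esterified with triol A2 (trifluoroacetic anhydride or a carbodiimide) to give 13. A2 needs a separate oxidation of 4 at C5 beforehand, and the esterification must pick O-5 among three phenols while joining a di-ortho-substituted acid to a di-ortho-substituted phenol, the slowest kind of ester formation. The chosen plan merges oxygenation and acylation into one event at the only C–H and turns the steric shielding of the carbonyl into an advantage.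

**Alternative 2:** the ester oxygen is removed, leading back to benzophenone A3. Forward, a Baeyer–Villiger oxidation of A3 with migration of the ring B aryl group would insert the oxygen. The two formyl groups are better substrates for peracids than the diaryl ketone and would have to be masked. The migratory preference between two electron-rich aryl groups is not secured by structure. A3 itself needs a Friedel–Crafts acylation at the hindered C5. This means more steps and two selectivity questions where the chosen plan has one.

**Alternative 3:** a biosynthesis-like sequence. Acid A1 is esterified at O-4 of 4 to give para-depside A4, C5 is hydroxylated to A5, and a base-mediated 1,2-acyl shift from O-4 to O-5 gives 13. The shift should be favourable, since O-4 gains a chelate with the formyl group. However, the plan still needs a classical esterification at a chelated phenol and a late C–H hydroxylation on a base-labile depside bearing two aldehydes. That is three uncertain operations for what the chosen key step does in one.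

Key step: step 7

## Steps

Step 1
Reactants: 1 orsellinic acid (2,4-dihydroxy-6-methylbenzoic acid)
Product: 2 benzyl orsellinate (benzyl 2,4-dihydroxy-6-methylbenzoate)
Conditions: BnBr, KHCO3, DMF, rt
Reagents that add atoms: benzyl bromide, BrCc1ccccc1
Why: Carboxylate O-alkylation (SN2); hydrogencarbonate deprotonates only the carboxylic acid, so the phenols stay free, and the mild conditions avoid decarboxylation.

Step 2
Reactants: 2 benzyl orsellinate
Product: 4 benzyl haematommate (benzyl 3-formyl-2,4-dihydroxy-6-methylbenzoate), via alpha-chloro ether 3 (not isolated)
Conditions: Cl2CHOMe, TiCl4, CH2Cl2, −10 → 0 °C; then aq. HCl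
Reagents that add atoms: dichloromethyl methyl ether, COC(Cl)Cl; water, O
Why: Rieche formylation; C3 is ortho to both titanium-bound oxygens, whereas C5 is ortho to only one and is crowded by the C6 methyl, so the electrophile should be delivered mainly to C3, and aqueous work-up hydrolyses 3 to the aldehyde.

Step 3
Reactants: 4 benzyl haematommate
Product: 5 benzyl 3-formyl-2-hydroxy-4-methoxy-6-methylbenzoate
Conditions: MeI (1.05 equiv), K2CO3 (1.0 equiv), acetone, rt
Reagents that add atoms: iodomethane, CI
Why: Williamson O-methylation; O-4 (para to the ester, the more acidic and less shielded hydroxyl) should react first, while O-2 is held between the ester and formyl carbonyls by hydrogen bonds.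

Step 4
Reactants: 5 benzyl 3-formyl-2-hydroxy-4-methoxy-6-methylbenzoate
Product: 6 benzyl 3-formyl-4-methoxy-2-(methoxymethoxy)-6-methylbenzoate
Conditions: NaH, DMF, 0 °C; MOMCl, 0 °C → rt
Reagents that add atoms: chloromethyl methyl ether, COCCl
Why: O-alkylation of the sodium phenoxide with a reactive alpha-chloro ether, which overcomes the hindrance and chelation of O-2; the ether masks the only phenol of ring A for the oxidative steps.

Step 5
Reactants: 6 benzyl 3-formyl-4-methoxy-2-(methoxymethoxy)-6-methylbenzoate
Product: 7 3-formyl-4-methoxy-2-(methoxymethoxy)-6-methylbenzoic acid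
Conditions: H2 (1 atm), 10% Pd/C, EtOAc, rt, stopped after 1 equiv of H2
Reagents that add atoms: none
Why: Hydrogenolysis of a benzyl ester under neutral conditions; the MOM ether is inert and the hindered, electron-rich aldehyde should be reduced much more slowly than the benzylic C–O bond is cleaved.

Step 6
Reactants: 7 3-formyl-4-methoxy-2-(methoxymethoxy)-6-methylbenzoic acid (2 equiv)
Product: 10 bis[3-formyl-4-methoxy-2-(methoxymethoxy)-6-methylbenzoyl] peroxide, via O-acylisourea 8 (not isolated), via peroxy acid 9 (not isolated)
Conditions: DCC, H2O2·urea (0.5 equiv per acid pair), CH2Cl2, −10 → 0 °C, dark; cold filtration, solution used directly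
Reagents that add atoms: hydrogen peroxide (as its urea adduct), OO
Why: Carbodiimide-mediated double acylation of hydrogen peroxide, a standard entry to diaroyl peroxides; the small alpha-effect nucleophiles H2O2 and 9 can reach the hindered acyl carbon of 8, and the neutral, cold, anhydrous medium is chosen to keep the flanked aldehyde and the MOM ether intact.

Step 7
Reactants: 4 benzyl haematommate; 10 bis[3-formyl-4-methoxy-2-(methoxymethoxy)-6-methylbenzoyl] peroxide
Product: 12 benzyl 3-formyl-5-{[3-formyl-4-methoxy-2-(methoxymethoxy)-6-methylbenzoyl]oxy}-2,4-dihydroxy-6-methylbenzoate, via cyclohexadienone 11 (not isolated)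
Conditions: K2CO3 (1.1 equiv), MeCN, 0 °C → rt, dark, Ar; then aq. NaH2PO4
Reagents that add atoms: none
Why: K2CO3 turns 4 into its phenoxide, an ambident nucleophile (a vinylogous β-dicarbonyl enolate) whose only hydrogen-bearing ring carbon is C5, ortho to O-4 and para to O-2. C5 attacks one oxygen of the weak O–O bond of 10 in an SN2-type displacement that expels the carboxylate of 7 and gives the 6-aroyloxycyclohexa-2,4-dienone 11; because the new sp3 carbon carries H, 11 should tautomerise at once to the aromatic catechol monoester 12, so the step is a dearomatisation–rearomatisation that forms the C5–O bond of the depside. The closest known reaction type is the ortho-acyloxylation of phenols with diaroyl peroxides to catechol monoesters, together with the alpha-acyloxylation of β-dicarbonyl enolates by dibenzoyl peroxide. No ring is closed and no stereocentre survives, the sp3 centre of 11 being erased on tautomerisation. Site selectivity is needed against ipso attack at C1 and C3: these carbons carry the ester and formyl groups, are more hindered and less electron-rich, and would lead to dienones that cannot rearomatise. Chemoselectivity is needed against attack at the aroyl carbon (plain O-acylation with release of a peroxy acid); the carbonyls of 10 are flanked by OCH2OMe and CH3, so the hindrance that slows a classical esterification here steers the nucleophile to the exposed peroxide oxygen. The MOM ether leaves 10 without a phenol of its own, so only ring B is oxidised, and the O-5 ester is the thermodynamic site because O-4 stays chelated to the formyl group, so no acyl shift is expected. The second half of 10 is returned as 7 and can go back into step 6.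

Step 8
Reactants: 12 benzyl 3-formyl-5-{[3-formyl-4-methoxy-2-(methoxymethoxy)-6-methylbenzoyl]oxy}-2,4-dihydroxy-6-methylbenzoate
Product: 13 benzyl 3-formyl-5-[(3-formyl-2-hydroxy-4-methoxy-6-methylbenzoyl)oxy]-2,4-dihydroxy-6-methylbenzoate
Conditions: TFA, CH2Cl2, H2O (trace), 0 °C → rt
Reagents that add atoms: none
Why: Acid-catalysed cleavage of an aryl methoxymethyl acetal through the oxocarbenium ion; aryl esters, the benzyl ester and aryl aldehydes are stable to trifluoroacetic acid at this temperature.

Step 9
Reactants: 13 benzyl ester of the target
Product: 14 target
Conditions: H2 (1 atm), 10% Pd/C, EtOAc, rt, stopped after 1 equiv of H2; filtration, concentration below 30 °C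
Reagents that add atoms: none
Why: Neutral hydrogenolysis of the benzyl ester, the usual end-game for formyl-bearing depside acids; the chelated aldehydes should react far more slowly than the benzyl ester, and the neutral, cold isolation avoids decarboxylation and ester cleavage.

## Compound list

1 | orsellinic acid (2,4-dihydroxy-6-methylbenzoic acid) | Cc1cc(O)cc(O)c1C(=O)O | starting material
2 | benzyl orsellinate (benzyl 2,4-dihydroxy-6-methylbenzoate) | Cc1cc(O)cc(O)c1C(=O)OCc1ccccc1 | intermediate
3 | benzyl 3-[chloro(methoxy)methyl]-2,4-dihydroxy-6-methylbenzoate (alpha-chloro ether, not isolated, racemic) | COC(Cl)c1c(O)cc(C)c(C(=O)OCc2ccccc2)c1O | intermediate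
4 | benzyl haematommate (benzyl 3-formyl-2,4-dihydroxy-6-methylbenzoate) | Cc1cc(O)c(C=O)c(O)c1C(=O)OCc1ccccc1 | intermediate
5 | benzyl 3-formyl-2-hydroxy-4-methoxy-6-methylbenzoate | COc1cc(C)c(C(=O)OCc2ccccc2)c(O)c1C=O | intermediate
6 | benzyl 3-formyl-4-methoxy-2-(methoxymethoxy)-6-methylbenzoate | COCOc1c(C=O)c(OC)cc(C)c1C(=O)OCc1ccccc1 | intermediate
7 | 3-formyl-4-methoxy-2-(methoxymethoxy)-6-methylbenzoic acid | COCOc1c(C=O)c(OC)cc(C)c1C(=O)O | intermediate
8 | O-[3-formyl-4-methoxy-2-(methoxymethoxy)-6-methylbenzoyl]-N,N'-dicyclohexylisourea (not isolated) | COCOc1c(C=O)c(OC)cc(C)c1C(=O)OC(=NC1CCCCC1)NC1CCCCC1 | intermediate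
9 | 3-formyl-4-methoxy-2-(methoxymethoxy)-6-methylperoxybenzoic acid (not isolated) | COCOc1c(C=O)c(OC)cc(C)c1C(=O)OO | intermediate
10 | bis[3-formyl-4-methoxy-2-(methoxymethoxy)-6-methylbenzoyl] peroxide | COCOc1c(C=O)c(OC)cc(C)c1C(=O)OOC(=O)c1c(C)cc(OC)c(C=O)c1OCOC | intermediate
11 | benzyl 5-{[3-formyl-4-methoxy-2-(methoxymethoxy)-6-methylbenzoyl]oxy}-3-formyl-2-hydroxy-6-methyl-4-oxocyclohexa-1,6(1),2-dienecarboxylate, i.e. the 6-aroyloxycyclohexa-2,4-dienone at C5 of ring B (not isolated, racemic) | O=CC1=C(O)C(C(=O)OCc2ccccc2)=C(C)C(OC(=O)c2c(C)cc(OC)c(C=O)c2OCOC)C1=O | intermediate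
12 | benzyl 3-formyl-5-{[3-formyl-4-methoxy-2-(methoxymethoxy)-6-methylbenzoyl]oxy}-2,4-dihydroxy-6-methylbenzoate | COCOc1c(C=O)c(OC)cc(C)c1C(=O)Oc1c(C)c(C(=O)OCc2ccccc2)c(O)c(C=O)c1O | intermediate
13 | benzyl ester of the target | COc1cc(C)c(C(=O)Oc2c(C)c(C(=O)OCc3ccccc3)c(O)c(C=O)c2O)c(O)c1C=O | intermediate
14 | target | COc1cc(C)c(C(=O)Oc2c(C)c(C(=O)O)c(O)c(C=O)c2O)c(O)c1C=O | target

## Step count and least certain steps

Total step count: 9. Longest linear sequence: 9 steps (1 → 2 → 4 → 5 → 6 → 7 → 10 → 12 → 13 → 14); compound 4 enters twice, as the precursor of ring A and as the ring B partner.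

**Step 7 (key step).** Most likely to go wrong:
- slow reaction of the electron-poor, chelated phenoxide, so that the peroxide decomposes first;
- electron transfer from the phenoxide to the peroxide, followed by decarboxylation of the aroyloxy radical or coupling of phenoxyl radicals;
- ipso attack at C3 with loss of the formyl group;
- residual attack at the aroyl carbon, which would release a peroxy acid that oxidises aldehydes.

Fallback: the same aryl C–O bond is made by cross-coupling instead of peroxide chemistry. It sets out from 4 and 7 and returns at 12. Compound 4 is brominated at its only free position (NBS, MeCN, 0 °C) to benzyl 5-bromo-3-formyl-2,4-dihydroxy-6-methylbenzoate F1. F1 is then coupled with acid 7 by nickel-catalysed, photosensitised C–O coupling of an aryl bromide with a carboxylic acid (NiBr2·glyme, dtbbpy, Ir(ppy)3, N-tert-butylisopropylamine, DMF, blue light, rt) to give 12.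

**Step 6.** Most likely to go wrong:
- Baeyer–Villiger oxidation of the aryl aldehyde by the transient peroxy acid;
- rearrangement of the hindered O-acylisourea to an N-acylurea before the peroxide nucleophile arrives;
- decomposition of the peroxide during handling.

Fallback: peroxy species are avoided altogether. It sets out from 7 (with 4 as partner) and returns at 12, replacing steps 6 and 7. Acid 7 (2 equiv) is exchanged onto (diacetoxyiodo)benzene, with acetic acid removed under vacuum with chlorobenzene, to give bis[3-formyl-4-methoxy-2-(methoxymethoxy)-6-methylbenzoyloxy](phenyl)-λ3-iodane F2. F2 should transfer one aroyloxy ligand to C5 of 4 (CH2Cl2, 0 °C) in an iodine(III)-mediated oxidative acyloxylation of the phenol, again through 11, to give 12.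

**Step 2.** Most likely to go wrong: poor site selectivity (formylation at C5 as well as C3) and double formylation.

Fallback: the formylation is made ortho-specific by leaving only one hydroxyl free. It sets out from 2 and returns at 4. The unchelated O-4 of 2 is protected selectively (MOMCl, iPr2NEt, CH2Cl2) to give benzyl 2-hydroxy-4-(methoxymethoxy)-6-methylbenzoate F3. The magnesium phenoxide of F3 is formylated (MgCl2, Et3N, paraformaldehyde, MeCN, reflux), a reaction that goes only ortho to the free hydroxyl and so can reach only C3, to give benzyl 3-formyl-2-hydroxy-4-(methoxymethoxy)-6-methylbenzoate F4. Acid (HCl, THF/H2O) removes the MOM group to give 4.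

**Step 3.** Most likely to go wrong: loss of selectivity between the two phenols (methylation at O-2 as well, or incomplete conversion).

Fallback: the order is reversed. It sets out from 2 and returns at 5. Compound 2 is methylated at the only unchelated hydroxyl, O-4 (MeI, K2CO3, acetone), to give benzyl 2-hydroxy-4-methoxy-6-methylbenzoate F5. F5 is then formylated ortho to its remaining hydroxyl by the same magnesium phenoxide method to give 5.

## Further compounds

F1 | step 7 | benzyl 5-bromo-3-formyl-2,4-dihydroxy-6-methylbenzoate | Cc1c(Br)c(O)c(C=O)c(O)c1C(=O)OCc1ccccc1
F2 | step 6 | bis[3-formyl-4-methoxy-2-(methoxymethoxy)-6-methylbenzoyloxy](phenyl)-λ3-iodane | COCOc1c(C=O)c(OC)cc(C)c1C(=O)OI(OC(=O)c1c(C)cc(OC)c(C=O)c1OCOC)c1ccccc1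
F3 | step 2 | benzyl 2-hydroxy-4-(methoxymethoxy)-6-methylbenzoate | COCOc1cc(C)c(C(=O)OCc2ccccc2)c(O)c1
F4 | step 2 | benzyl 3-formyl-2-hydroxy-4-(methoxymethoxy)-6-methylbenzoate | COCOc1cc(C)c(C(=O)OCc2ccccc2)c(O)c1C=O
F5 | step 3 | benzyl 2-hydroxy-4-methoxy-6-methylbenzoate | COc1cc(C)c(C(=O)OCc2ccccc2)c(O)c1
A1 | alternative 1 | 3-formyl-2-hydroxy-4-methoxy-6-methylbenzoic acid | COc1cc(C)c(C(=O)O)c(O)c1C=O
A2 | alternative 1 | benzyl 3-formyl-2,4,5-trihydroxy-6-methylbenzoate | Cc1c(O)c(O)c(C=O)c(O)c1C(=O)OCc1ccccc1
A3 | alternative 2 | benzyl 3-formyl-5-(3-formyl-2-hydroxy-4-methoxy-6-methylbenzoyl)-2,4-dihydroxy-6-methylbenzoate | COc1cc(C)c(C(=O)c2c(C)c(C(=O)OCc3ccccc3)c(O)c(C=O)c2O)c(O)c1C=O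
A4 | alternative 3 | benzyl 3-formyl-4-[(3-formyl-2-hydroxy-4-methoxy-6-methylbenzoyl)oxy]-2-hydroxy-6-methylbenzoate | COc1cc(C)c(C(=O)Oc2cc(C)c(C(=O)OCc3ccccc3)c(O)c2C=O)c(O)c1C=O
A5 | alternative 3 | benzyl 3-formyl-4-[(3-formyl-2-hydroxy-4-methoxy-6-methylbenzoyl)oxy]-2,5-dihydroxy-6-methylbenzoate | COc1cc(C)c(C(=O)Oc2c(O)c(C)c(C(=O)OCc3ccccc3)c(O)c2C=O)c(O)c1C=O
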